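**Retrosynthetic overview**
Ring names: A = methoxyquinone ring (C1–C4, C4a, C8a); B = the phenol ring fused to it (C5–C8); C and D = quinone and dihydroxybenzene rings of the naphthazarin half (primed locants). The end game is O-methylation of a C2 hydroxyquinone, preceded by release of rings C/D from a 1,4,5,8-tetramethoxynaphthalene.
Key disconnection: ring A is opened at C2=C3 and at C1–C8a, giving dimethyl oxalate (C1, C2) and an aryl methyl ketone (C3, C4 on C4a). In the forward direction a 1,4-C,C-dianion and this 1,2-dielectrophile combine in a [4+2] sense.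
Enabling feature: C1 and C2 of ring A are neighbouring carbons that both sit at the carboxyl oxidation level, which is an oxalyl unit. C3 is the methyl carbon of the C4 ketone, so it can be an enolate. C8a is the ring B carbon flanked by the C8 oxygen and the C4 acyl group, so it can be an aryllithium (from a bromide) held by both oxygens.
The hindered C5–C2' biaryl bond is made beforehand by Negishi coupling of a 2-naphthylzinc (from naphthazarin) with a 2-bromo-6-iodoacetophenone (from 2-bromo-5-methylanisole). Iodine couples and bromine is kept for the key step.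
Ring order: rings C/D and ring B are bought intact. Ring A is the only ring formed, in the key step and already at the quinone oxidation level.

Key step: step 7

Assumption: the target is drawn without a descriptor for the C5–C2' axis, so the axis is made racemic. The naphthazarin half is written in the tautomer of the given structure, since its tautomers interconvert and are one compound.

Step 1
Reactants: 1 naphthazarin (5,8-dihydroxynaphthalene-1,4-dione)
Product: 3 1,4,5,8-tetramethoxynaphthalene, via naphthalene-1,4,5,8-tetrol 2 (not isolated)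
Conditions: Na2S2O4, NaOH, Bu4NBr (cat.), THF/H2O, N2, rt; then Me2SO4, rt to 40 °C
Reagents that add atoms: dimethyl sulfate, COS(=O)(=O)OC
Why: Reductive methylation, in which dithionite reduces the quinone to the tetrol and its phenoxides undergo Williamson O-methylation under inert gas before re-oxidation can occur.

Step 2
Reactants: 3 1,4,5,8-tetramethoxynaphthalene
Product: 4 2-bromo-1,4,5,8-tetramethoxynaphthalene
Conditions: NBS (1 equiv), CH2Cl2, 0 °C to rt
Reagents that add atoms: N-bromosuccinimide, O=C1CCC(=O)N1Br
Why: Electrophilic aromatic bromination of a very electron-rich arene whose four free positions are equivalent, so that one equivalent of NBS should stop at the monobromide.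

Step 3
Reactants: 4 2-bromo-1,4,5,8-tetramethoxynaphthalene
Product: 6 2-bromo-1,4,5,8-tetramethoxy-3-methylnaphthalene, via (3-bromo-1,4,5,8-tetramethoxynaphthalen-2-yl)lithium 5 (not isolated)
Conditions: LiN(i-Pr)2, THF, -78 °C; then MeI, -78 °C to rt
Reagents that add atoms: iodomethane, CI
Why: Directed ortho metalation at the only C–H flanked by both Br and OMe (the most acidic site, with an amide base that does not exchange bromine), followed by alkylation of the cold aryllithium with MeI.

Step 4
Reactants: 7 2-bromo-5-methylanisole (1-bromo-2-methoxy-4-methylbenzene)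
Product: 8 1-bromo-5-iodo-2-methoxy-4-methylbenzene
Conditions: NIS, CF3CO2H (cat.), MeCN, rt
Reagents that add atoms: N-iodosuccinimide, O=C1CCC(=O)N1I
Why: Electrophilic aromatic iodination with acid-activated NIS, directed para to the methoxy group and ortho to the methyl group, as is usual for anisoles.

Step 5
Reactants: 8 1-bromo-5-iodo-2-methoxy-4-methylbenzene
Product: 10 1-(2-bromo-6-iodo-3-methoxy-5-methylphenyl)ethan-1-one, via (2-bromo-6-iodo-3-methoxy-5-methylphenyl)lithium 9 (not isolated)
Conditions: LiN(i-Pr)2, THF, -78 °C; then MeC(O)N(OMe)Me, -78 °C to 0 °C; 1 M HCl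
Reagents that add atoms: N-methoxy-N-methylacetamide, CC(=O)N(C)OC
Why: Deprotonative lithiation at the C–H between the two halogens (the most acidic site and also the end point of any halogen dance), followed by a Weinreb ketone synthesis whose chelated adduct prevents over-addition.

Step 6
Reactants: 6 2-bromo-1,4,5,8-tetramethoxy-3-methylnaphthalene; 10 1-(2-bromo-6-iodo-3-methoxy-5-methylphenyl)ethan-1-one
Product: 13 1-[2-bromo-3-methoxy-5-methyl-6-(1,4,5,8-tetramethoxy-3-methylnaphthalen-2-yl)phenyl]ethan-1-one, via naphthyllithium 11 (not isolated), via naphthylzinc chloride 12 (not isolated)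
Conditions: 6, n-BuLi, THF, -78 °C; ZnCl2, -78 °C to rt; then 10, PdCl2(IPent)(3-chloropyridine) (cat., IPent = 1,3-bis[2,6-di(pentan-3-yl)phenyl]imidazol-2-ylidene), THF/NMP, rt to 50 °C
Reagents that add atoms: none
Why: Negishi cross-coupling, in which zerovalent palladium inserts into C–I much faster than into C–Br, the arylzinc tolerates the enolisable ketone, and bulky carbene-palladium catalysts have close precedent for tetra-ortho-substituted biaryls near room temperature, the new axis being formed as a racemate.

Step 7
Reactants: 13 1-[2-bromo-3-methoxy-5-methyl-6-(1,4,5,8-tetramethoxy-3-methylnaphthalen-2-yl)phenyl]ethan-1-one; 14 dimethyl oxalate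
Product: 18 2-hydroxy-8-methoxy-6-methyl-5-(1,4,5,8-tetramethoxy-3-methylnaphthalen-2-yl)naphthalene-1,4-dione, via potassium enolate 15 (not isolated), via C-lithio O-potassio dianion 16 (not isolated), via aryl glyoxylate enolate 17 (not isolated)
Conditions: KH, THF, 0 °C; t-BuLi (2 equiv), -78 °C; 14 (1 equiv, slow addition), -78 °C to rt; 1 M HCl
Reagents that add atoms: none
Why: Proposed new method: KH converts the methyl ketone into its enolate (self-protection, with H2 as the only by-product), t-BuLi exchanges the bromine at C8a faster than it can metalate any methoxyarene C–H, and the resulting 1,4-C,C-dianion meets dimethyl oxalate, the aryllithium being acylated to the aryl glyoxylate and the enolate carbon then attacking the remaining ester (Claisen/Dieckmann), so that C8a–C1 and C3–C2 are made in one flask and ring A appears directly at the quinone oxidation level. The closest known reactions are the [4+2] cyclisation of 2,2'-dilithiobiaryls with dialkyl oxalates to six-membered 1,2-diones, the mono-acylation of aryllithiums by oxalates, and halogen-lithium exchange on substrates whose acidic site was first deprotonated with KH, and what is new is the pairing of an aryllithium with a ketone enolate as the 1,4-dinucleophile. Ring A closes in the favoured 6-(enolendo)-exo-trig mode, whereas aldol attack on the glyoxylate ketone would be a disfavoured and reversible 5-(enolendo)-exo-trig closure, and loss of methoxide followed by deprotonation to the vinylogous carboxylate of the hydroxyquinone is an irreversible sink. No stereocentre is created and the biaryl axis is untouched. The oxygen pattern of ring A needs no external control, because oxalate is symmetrical and connectivity alone makes the carbon bonded to C8a the C1 carbonyl beside C8–OMe and the carbon bonded to the former methyl group the enolised C2–OH. One oxalate per dianion is secured by slow addition of one equivalent, since the intramolecular second acylation should outrun a second intermolecular one, and the flanking C8 methoxy and enolate oxygens hold the lithium at C8a.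

Step 8
Reactants: 18 2-hydroxy-8-methoxy-6-methyl-5-(1,4,5,8-tetramethoxy-3-methylnaphthalen-2-yl)naphthalene-1,4-dione
Product: 20 5-(5,8-dihydroxy-3-methyl-1,4-dioxo-1,4-dihydronaphthalen-2-yl)-2,8-dihydroxy-6-methylnaphthalene-1,4-dione, via leuco tetrol 19 (not isolated)
Conditions: BBr3 (excess), CH2Cl2, -78 °C to rt; H2O; then air, EtOAc/aq. pH 7 buffer, rt
Reagents that add atoms: none
Why: Lewis-acid aryl methyl ether cleavage of all five ethers (neighbouring peri oxygens chelate boron and speed each following cleavage), after which the liberated naphthalene-1,4,5,8-tetrol is autoxidised on aerobic work-up to the naphthazarin.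

Step 9
Reactants: 20 5-(5,8-dihydroxy-3-methyl-1,4-dioxo-1,4-dihydronaphthalen-2-yl)-2,8-dihydroxy-6-methylnaphthalene-1,4-dione
Product: 21 8'-hydroxy-3-methoxyisodiospyrin (target)
Conditions: HCl (cat.), MeOH, reflux
Reagents that add atoms: methanol, CO
Why: Acid-catalysed Fischer-type etherification of a 2-hydroxy-1,4-naphthoquinone (a vinylogous carboxylic acid), which under thermodynamic control gives the 2-methoxy-1,4-quinone and leaves the hydrogen-bonded peri phenols untouched.

**Compound list**
1 | naphthazarin (5,8-dihydroxynaphthalene-1,4-dione) | O=C1C=CC(=O)c2c(O)ccc(O)c12 | starting material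
2 | naphthalene-1,4,5,8-tetrol | Oc1ccc(O)c2c(O)ccc(O)c12 | intermediate
3 | 1,4,5,8-tetramethoxynaphthalene | COc1ccc(OC)c2c(OC)ccc(OC)c12 | intermediate
4 | 2-bromo-1,4,5,8-tetramethoxynaphthalene | COc1c(Br)cc(OC)c2c(OC)ccc(OC)c12 | intermediate
5 | (3-bromo-1,4,5,8-tetramethoxynaphthalen-2-yl)lithium | COc1c(Br)c([Li])c(OC)c2c(OC)ccc(OC)c12 | intermediate
6 | 2-bromo-1,4,5,8-tetramethoxy-3-methylnaphthalene | COc1c(Br)c(C)c(OC)c2c(OC)ccc(OC)c12 | intermediate
7 | 2-bromo-5-methylanisole | COc1cc(C)ccc1Br | starting material
8 | 1-bromo-5-iodo-2-methoxy-4-methylbenzene | COc1cc(C)c(I)cc1Br | intermediate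
9 | (2-bromo-6-iodo-3-methoxy-5-methylphenyl)lithium | COc1cc(C)c(I)c([Li])c1Br | intermediate
10 | 1-(2-bromo-6-iodo-3-methoxy-5-methylphenyl)ethan-1-one | COc1cc(C)c(I)c(C(C)=O)c1Br | intermediate
11 | (1,4,5,8-tetramethoxy-3-methylnaphthalen-2-yl)lithium | COc1c([Li])c(C)c(OC)c2c(OC)ccc(OC)c12 | intermediate
12 | (1,4,5,8-tetramethoxy-3-methylnaphthalen-2-yl)zinc chloride | COc1c([Zn]Cl)c(C)c(OC)c2c(OC)ccc(OC)c12 | intermediate
13 | 1-[2-bromo-3-methoxy-5-methyl-6-(1,4,5,8-tetramethoxy-3-methylnaphthalen-2-yl)phenyl]ethan-1-one (racemic axis) | COc1cc(C)c(-c2c(C)c(OC)c3c(OC)ccc(OC)c3c2OC)c(C(C)=O)c1Br | intermediate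
14 | dimethyl oxalate | COC(=O)C(=O)OC | starting material
15 | potassium enolate of 13 | COc1cc(C)c(-c2c(C)c(OC)c3c(OC)ccc(OC)c3c2OC)c(C(=C)O[K])c1Br | intermediate
16 | C-lithio O-potassio dianion | COc1cc(C)c(-c2c(C)c(OC)c3c(OC)ccc(OC)c3c2OC)c(C(=C)O[K])c1[Li] | intermediate
17 | aryl glyoxylate enolate (methyl 2-aryl-2-oxoacetate carrying the potassium enolate) | COc1cc(C)c(-c2c(C)c(OC)c3c(OC)ccc(OC)c3c2OC)c(C(=C)O[K])c1C(=O)C(=O)OC | intermediate
18 | 2-hydroxy-8-methoxy-6-methyl-5-(1,4,5,8-tetramethoxy-3-methylnaphthalen-2-yl)naphthalene-1,4-dione | OC1=CC(=O)c2c(-c3c(C)c(OC)c4c(OC)ccc(OC)c4c3OC)c(C)cc(OC)c2C1=O | intermediate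
19 | 2,8-dihydroxy-6-methyl-5-(1,4,5,8-tetrahydroxy-3-methylnaphthalen-2-yl)naphthalene-1,4-dione (leuco tetrol) | OC1=CC(=O)c2c(-c3c(C)c(O)c4c(O)ccc(O)c4c3O)c(C)cc(O)c2C1=O | intermediate
20 | 5-(5,8-dihydroxy-3-methyl-1,4-dioxo-1,4-dihydronaphthalen-2-yl)-2,8-dihydroxy-6-methylnaphthalene-1,4-dione | OC1=CC(=O)c2c(C3=C(C)C(=O)c4c(O)ccc(O)c4C3=O)c(C)cc(O)c2C1=O | intermediate
21 | 8'-hydroxy-3-methoxyisodiospyrin | COC1=CC(=O)c2c(C3=C(C)C(=O)c4c(O)ccc(O)c4C3=O)c(C)cc(O)c2C1=O | target

**Step count and risks**
Total steps: 9. Longest linear sequence: 7 (steps 1, 2, 3, 6, 7, 8, 9).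

**Step 7 (the proposed new method).**
- What may go wrong: the two carbanionic sites are acylated by separate oxalate molecules, the aryllithium is protonated before acylation, or the five-membered aldol closure reverses only slowly.
- The fallback uses known chemistry and makes the two bonds one after the other. It sets out from 13.
- A crossed Claisen condensation with 14 (NaOMe, MeOH/THF, rt to 50 °C) gives methyl 4-[2-bromo-3-methoxy-5-methyl-6-(1,4,5,8-tetramethoxy-3-methylnaphthalen-2-yl)phenyl]-2,4-dioxobutanoate F1.
- Its acidic 1,3-dicarbonyl unit is deprotonated with KH, and bromine-lithium exchange with t-BuLi at -78 °C follows.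
- Parham cyclisation of the aryllithium onto the ester then closes ring A and comes back to the route at 18.

**Step 6.**
- What may go wrong: transmetalation and reductive elimination are slow at a palladium centre that carries two di-ortho-substituted aryl groups. This leaves time for insertion into the C–Br bond and for protodemetalation of the arylzinc.
- The fallback shrinks the ortho group during coupling and builds the ketone afterwards. It sets out from 8.
- Compound 8 is lithiated as in step 5 (9) and trapped with 4-toluenesulfonyl cyanide to give 2-bromo-6-iodo-3-methoxy-5-methylbenzonitrile F2.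
- Negishi coupling of F2 with 12 gives 2-bromo-3-methoxy-5-methyl-6-(1,4,5,8-tetramethoxy-3-methylnaphthalen-2-yl)benzonitrile F3.
- Addition of MeMgBr (CuBr cat., toluene/THF, reflux) and hydrolysis of the ketimine with warm aqueous HCl comes back to the route at 13.

**Step 8.**
- What may go wrong: ether cleavage stays incomplete at the crowded peri positions, or the very electron-rich tetrol degrades before it is oxidised.
- The fallback reverses the order of events and sets out from 18.
- Oxidative demethylation with (NH4)2Ce(NO3)6 (MeCN/H2O, 0 °C) gives 5-(5,8-dimethoxy-3-methyl-1,4-dioxo-1,4-dihydronaphthalen-2-yl)-2-hydroxy-8-methoxy-6-methylnaphthalene-1,4-dione F4.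
- Which ring of the tetramethoxynaphthalene is oxidised is without consequence, because both outcomes lead to the same naphthazarin after ether cleavage.
- Chelation-assisted cleavage of the three remaining peri methyl ethers with AlCl3 (CH2Cl2, rt) comes back to the route at 20.

**Further compounds**
F1 | step 7 | methyl 4-[2-bromo-3-methoxy-5-methyl-6-(1,4,5,8-tetramethoxy-3-methylnaphthalen-2-yl)phenyl]-2,4-dioxobutanoate | COC(=O)C(=O)CC(=O)c1c(Br)c(OC)cc(C)c1-c1c(C)c(OC)c2c(OC)ccc(OC)c2c1OC
F2 | step 6 | 2-bromo-6-iodo-3-methoxy-5-methylbenzonitrile | COc1cc(C)c(I)c(C#N)c1Br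
F3 | step 6 | 2-bromo-3-methoxy-5-methyl-6-(1,4,5,8-tetramethoxy-3-methylnaphthalen-2-yl)benzonitrile | COc1cc(C)c(-c2c(C)c(OC)c3c(OC)ccc(OC)c3c2OC)c(C#N)c1Br
F4 | step 8 | 5-(5,8-dimethoxy-3-methyl-1,4-dioxo-1,4-dihydronaphthalen-2-yl)-2-hydroxy-8-methoxy-6-methylnaphthalene-1,4-dione | OC1=CC(=O)c2c(C3=C(C)C(=O)c4c(OC)ccc(OC)c4C3=O)c(C)cc(OC)c2C1=O
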